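**Plan**
- The butenolide is cut last: its O–CH2–C(chain)=CH atoms are those of propargyl alcohol and its carbonyl carbon is CO2, so the chain–ring C–C bond, the ring C–CO bond and the lactone C–O bond are cut together, back to a homoallylic Grignard reagent.
- The chain is cut at the CH2–CH2 bond next to each trisubstituted alkene (oxirane opening; alkyl–alkenyl Negishi coupling), each E-alkene coming from a terminal alkyne.
- The cyclohexene is cut at its three C–CH3 bonds (enol triflate coupling, enolate methylation, conjugate addition), back to 2-allylcyclohex-2-enone.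
- Forward: the carbocycle is made first, the chain is grown outward from it in two alkyne carbometalation cycles, and the lactone ring closes in the last step.
- Stereochemistry: C6 comes from a copper-catalysed asymmetric conjugate addition, quaternary C1 from methylation anti to the C6 methyl, and both E-alkenes from syn carboalumination.

Key step: step 15

Assumption: the phosphoramidite antipode that gives the 3R centre on 2-allylcyclohex-2-enone is taken to be the one that does so on 2-methylcyclohex-2-enone; if the other sense is found, the enantiomeric ligand is used.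

**Step 1**
Reactants: 1 2-methoxybenzoic acid; 2 allyl bromide (3-bromoprop-1-ene)
Product: 4 2-allylcyclohex-2-en-1-one, via dienecarboxylic acid 3 (not isolated)
Conditions: Li, NH3(l)/THF, −78 °C; 2, −78 °C → rt; then 2 M HCl, reflux
Reagents that add atoms: water, O
Why: Birch reductive alkylation allylates the dianion of the dihydrobenzoate at the carboxyl-bearing carbon, and acid then hydrolyses the enol ether, decarboxylates the β-keto acid and moves the ring alkene into conjugation, so the allyl group ends at C2 only.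

**Step 2**
Reactants: 4 2-allylcyclohex-2-en-1-one
Product: 6 (3R)-2-allyl-3-methylcyclohex-1-en-1-yl acetate, via dimethylaluminium enolate 5 (not isolated)
Conditions: AlMe3, CuO2C(C4H3S) (copper thiophene-2-carboxylate, 5 mol%), (R)-BINOL-derived phosphoramidite bearing a bis[(S)-1-phenylethyl]amino group (10 mol%), Et2O, −30 °C; then Ac2O, −30 °C → rt; aq. work-up
Reagents that add atoms: trimethylaluminium, C[Al](C)C; acetic anhydride, CC(=O)OC(C)=O
Why: In this copper-catalysed asymmetric conjugate addition of a trialkylalane to an α-substituted cyclohexenone the chiral phosphoramidite–copper complex selects the enone face and so sets C3 as R, and O-acetylation of the aluminium enolate stores the enolate with its double bond fixed between C1 and C2.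

**Step 3**
Reactants: 6 (3R)-2-allyl-3-methylcyclohex-1-en-1-yl acetate
Product: 8 (2R,3R)-2-allyl-2,3-dimethylcyclohexan-1-one, via lithium enolate 7 (not isolated)
Conditions: MeLi (2.1 equiv), THF, 0 °C; then MeI, DMPU, −78 → 0 °C; aq. work-up
Reagents that add atoms: iodomethane, CI
Why: MeLi cleaves the enol acetate to the regiodefined lithium enolate, whose C3 methyl sits pseudoaxial to avoid A(1,2) strain with the allyl group, so SN2 methylation of the enolate should come in axially on the opposite face and set quaternary C2 as R with the two methyl groups trans.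

**Step 4**
Reactants: 8 (2R,3R)-2-allyl-2,3-dimethylcyclohexan-1-one
Product: 9 (5R,6R)-6-allyl-5,6-dimethylcyclohex-1-en-1-yl trifluoromethanesulfonate
Conditions: KN(SiMe3)2, THF, −78 °C; PhNTf2, −78 °C → rt; NH4Cl work-up
Reagents that add atoms: N-phenylbis(trifluoromethanesulfonimide), O=S(=O)(N(c1ccccc1)S(=O)(=O)C(F)(F)F)C(F)(F)F
Why: Only C6 of the ketone carries α-hydrogens, so enol triflate formation can give one regioisomer only and neither stereocentre can epimerise.

**Step 5**
Reactants: 9 (5R,6R)-6-allyl-5,6-dimethylcyclohex-1-en-1-yl trifluoromethanesulfonate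
Product: 10 (5R,6R)-6-allyl-1,5,6-trimethylcyclohex-1-ene
Conditions: MeMgBr, Fe(acac)3 (5 mol%), THF/NMP, −30 → 0 °C
Reagents that add atoms: methylmagnesium bromide, C[Mg]Br
Why: Iron-catalysed Kumada-type cross-coupling of an enol triflate with MeMgBr replaces C–O by C–CH3 at low temperature and tolerates both the neighbouring quaternary carbon and the isolated terminal alkene.

**Step 6**
Reactants: 10 (5R,6R)-6-allyl-1,5,6-trimethylcyclohex-1-ene
Product: 12 3-[(1R,6R)-1,2,6-trimethylcyclohex-2-en-1-yl]propan-1-ol, via B-alkyl-9-BBN adduct 11 (not isolated)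
Conditions: 9-BBN, THF, 0 °C → rt; then NaOH, H2O2, 0 °C
Reagents that add atoms: hydrogen peroxide, OO
Why: In this Brown hydroboration–oxidation the bulky dialkylborane adds anti-Markovnikov to the monosubstituted alkene and leaves the trisubstituted ring alkene alone, and alkaline peroxide replaces boron by hydroxyl.

**Step 7**
Reactants: 12 3-[(1R,6R)-1,2,6-trimethylcyclohex-2-en-1-yl]propan-1-ol
Product: 13 3-[(1R,6R)-1,2,6-trimethylcyclohex-2-en-1-yl]propanal
Conditions: TEMPO (10 mol%), PhI(OAc)2, CH2Cl2, rt
Reagents that add atoms: none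
Why: Oxoammonium (TEMPO) oxidation with PhI(OAc)2 as terminal oxidant stops at the aldehyde and does not touch the ring alkene.

**Step 8**
Reactants: 13 3-[(1R,6R)-1,2,6-trimethylcyclohex-2-en-1-yl]propanal
Product: 14 (5R,6R)-6-(but-3-yn-1-yl)-1,5,6-trimethylcyclohex-1-ene
Conditions: dimethyl (1-diazo-2-oxopropyl)phosphonate, K2CO3, MeOH, 0 °C → rt
Reagents that add atoms: dimethyl (1-diazo-2-oxopropyl)phosphonate, COP(=O)(OC)C(=[N+]=[N-])C(C)=O
Why: Ohira–Bestmann (Seyferth–Gilbert) homologation converts the aldehyde, which has no stereocentre at its α-carbon, into the terminal alkyne under mild carbonate conditions.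

**Step 9**
Reactants: 14 (5R,6R)-6-(but-3-yn-1-yl)-1,5,6-trimethylcyclohex-1-ene
Product: 16 (5R,6R)-6-[(3E)-4-iodo-3-methylbut-3-en-1-yl]-1,5,6-trimethylcyclohex-1-ene, via alkenyldimethylalane 15 (not isolated)
Conditions: AlMe3, Cp2ZrCl2 (20 mol%), CH2Cl2, 0 °C → rt; then I2, THF, −30 → 0 °C; aq. work-up
Reagents that add atoms: trimethylaluminium, C[Al](C)C; iodine, II
Why: Zirconium-catalysed carboalumination (Negishi) adds methyl and aluminium syn across the terminal alkyne with aluminium on the terminal carbon, and iodinolysis of the C–Al bond with retention gives the E-alkenyl iodide.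

**Step 10**
Reactants: 16 (5R,6R)-6-[(3E)-4-iodo-3-methylbut-3-en-1-yl]-1,5,6-trimethylcyclohex-1-ene; 17 (4-bromobut-1-yn-1-yl)trimethylsilane
Product: 19 trimethyl{(5E)-6-methyl-8-[(1R,6R)-1,2,6-trimethylcyclohex-2-en-1-yl]oct-5-en-1-yn-1-yl}silane, via butynylzinc bromide 18 (not isolated)
Conditions: 17, Zn dust, LiCl, THF, 50 °C; then 16, Pd(PPh3)4 (5 mol%), THF, rt
Reagents that add atoms: none
Why: In this Negishi coupling zinc inserts into the primary bromide and zerovalent palladium joins the alkylzinc to the alkenyl iodide with retention of the E geometry, while the silyl group keeps the alkyne terminus inert.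

**Step 11**
Reactants: 19 trimethyl{(5E)-6-methyl-8-[(1R,6R)-1,2,6-trimethylcyclohex-2-en-1-yl]oct-5-en-1-yn-1-yl}silane
Product: 20 (5R,6R)-1,5,6-trimethyl-6-[(3E)-3-methyloct-3-en-7-yn-1-yl]cyclohex-1-ene
Conditions: K2CO3, MeOH/THF, rt
Reagents that add atoms: none
Why: Base-catalysed methanolysis of the alkynyl C–Si bond (protodesilylation) frees the terminal alkyne and affects nothing else in this hydrocarbon.

**Step 12**
Reactants: 20 (5R,6R)-1,5,6-trimethyl-6-[(3E)-3-methyloct-3-en-7-yn-1-yl]cyclohex-1-ene; 21 oxirane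
Product: 24 (3E,7E)-4,8-dimethyl-10-[(1R,6R)-1,2,6-trimethylcyclohex-2-en-1-yl]deca-3,7-dien-1-ol, via dienyldimethylalane 22 (not isolated), via lithium alanate 23 (not isolated)
Conditions: AlMe3, Cp2ZrCl2 (20 mol%), CH2Cl2, 0 °C → rt; volatiles removed; n-BuLi, hexane/THF, −78 → 0 °C; 21, −78 °C → rt; H2O work-up
Reagents that add atoms: trimethylaluminium, C[Al](C)C
Why: A second zirconium-catalysed carboalumination sets the second E-trisubstituted alkene, and conversion of the alkenylalane into its lithium alanate makes the alkenyl group nucleophilic enough for epoxide ring opening of oxirane with retention of geometry, which gives the homoallylic alcohol.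

**Step 13**
Reactants: 24 (3E,7E)-4,8-dimethyl-10-[(1R,6R)-1,2,6-trimethylcyclohex-2-en-1-yl]deca-3,7-dien-1-ol
Product: 25 (5R,6R)-6-[(3E,7E)-10-bromo-3,7-dimethyldeca-3,7-dien-1-yl]-1,5,6-trimethylcyclohex-1-ene
Conditions: CBr4, PPh3, 2,6-lutidine, CH2Cl2, 0 °C
Reagents that add atoms: carbon tetrabromide, BrC(Br)(Br)Br
Why: In the Appel reaction bromide displaces the alkoxyphosphonium group by SN2 at the primary carbon under near-neutral conditions, so the trisubstituted alkenes should neither migrate nor cyclise.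

**Step 14**
Reactants: 25 (5R,6R)-6-[(3E,7E)-10-bromo-3,7-dimethyldeca-3,7-dien-1-yl]-1,5,6-trimethylcyclohex-1-ene
Product: 26 (3E,7E)-4,8-dimethyl-10-[(1R,6R)-1,2,6-trimethylcyclohex-2-en-1-yl]deca-3,7-dien-1-ylmagnesium bromide
Conditions: Mg turnings (I2 crystal), Et2O, reflux; solution titrated and used at once
Reagents that add atoms: magnesium, [Mg]
Why: Grignard formation by insertion of magnesium into the primary C–Br bond; closure of the homoallylic reagent to a cyclopropylcarbinyl species would put magnesium on a tertiary carbon and is unfavourable, so the E geometry should hold when the solution is used promptly.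

**Step 15**
Reactants: 26 (3E,7E)-4,8-dimethyl-10-[(1R,6R)-1,2,6-trimethylcyclohex-2-en-1-yl]deca-3,7-dien-1-ylmagnesium bromide; 27 prop-2-yn-1-ol; 28 carbon dioxide
Product: 32 4-{(3E,7E)-4,8-dimethyl-10-[(1R,6R)-1,2,6-trimethylcyclohex-2-en-1-yl]deca-3,7-dien-1-yl}furan-2(5H)-one, via bromomagnesium propargyl alkoxide 29 (not isolated), via oxamagnesacycle 30 (not isolated), via hydroxy acid 31 (not isolated)
Conditions: 27 (0.9 equiv), EtMgBr (0.9 equiv), Et2O, 0 °C; CuI (10 mol%); 26 (1.0 equiv), −10 °C → rt; CO2 (g), −20 °C → rt; 2 M HCl, rt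
Reagents that add atoms: none
Why: The alkoxide oxygen of 29 holds magnesium next to the alkyne, and the copper-catalysed transfer of the primary alkyl group goes to the internal alkyne carbon while magnesium ends on the terminal carbon, trans to the new chain, inside the five-membered oxamagnesacycle 30 (anti carbomagnesiation). CO2 inserts into the alkenyl C–Mg bond with retention, so after acidification the carboxyl and CH2OH groups of 31 are cis on the alkene and the butenolide closes by 5-exo-trig lactonisation of the hydroxyl onto the carboxyl carbon. The closest known reaction type is the CuI-catalysed addition of Grignard reagents to propargylic alcohols with electrophilic trapping of the alkenylmagnesium, a known reaction in which unactivated primary alkyl Grignard reagents are the slower class. No stereocentre is formed; the two selectivities needed, alkyl to the internal carbon and anti addition, both follow from the chelate, and the E-alkenes and the two ring stereocentres are not touched. The alkoxide is made with EtMgBr so that 26 is not spent on the O–H, and 27 is kept slightly short of 26 so that no alkyne C–H is left to protonate 30; the small excess of 26 ends as a carboxylic acid that a base wash removes.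

**Compound list**
1 | 2-methoxybenzoic acid | COc1ccccc1C(=O)O | starting material
2 | allyl bromide (3-bromoprop-1-ene) | C=CCBr | starting material
3 | 1-allyl-2-methoxycyclohexa-2,5-diene-1-carboxylic acid | COC1=CCC=CC1(CC=C)C(=O)O | intermediate
4 | 2-allylcyclohex-2-en-1-one | C=CCC1=CCCCC1=O | intermediate
5 | {[(3R)-2-allyl-3-methylcyclohex-1-en-1-yl]oxy}dimethylalane | C[Al](C)OC1=C(CC=C)[C@H](C)CCC1 | intermediate
6 | (3R)-2-allyl-3-methylcyclohex-1-en-1-yl acetate | CC(=O)OC1=C(CC=C)[C@H](C)CCC1 | intermediate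
7 | lithium (3R)-2-allyl-3-methylcyclohex-1-en-1-olate | [Li]OC1=C(CC=C)[C@H](C)CCC1 | intermediate
8 | (2R,3R)-2-allyl-2,3-dimethylcyclohexan-1-one | O=C1CCC[C@@H](C)[C@@]1(C)CC=C | intermediate
9 | (5R,6R)-6-allyl-5,6-dimethylcyclohex-1-en-1-yl trifluoromethanesulfonate | O=S(=O)(OC1=CCC[C@@H](C)[C@@]1(C)CC=C)C(F)(F)F | intermediate
10 | (5R,6R)-6-allyl-1,5,6-trimethylcyclohex-1-ene | CC1=CCC[C@@H](C)[C@@]1(C)CC=C | intermediate
11 | 9-{3-[(1R,6R)-1,2,6-trimethylcyclohex-2-en-1-yl]propyl}-9-borabicyclo[3.3.1]nonane | CC1=CCC[C@@H](C)[C@@]1(C)CCCB1C2CCCC1CCC2 | intermediate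
12 | 3-[(1R,6R)-1,2,6-trimethylcyclohex-2-en-1-yl]propan-1-ol | CC1=CCC[C@@H](C)[C@@]1(C)CCCO | intermediate
13 | 3-[(1R,6R)-1,2,6-trimethylcyclohex-2-en-1-yl]propanal | CC1=CCC[C@@H](C)[C@@]1(C)CCC=O | intermediate
14 | (5R,6R)-6-(but-3-yn-1-yl)-1,5,6-trimethylcyclohex-1-ene | CC1=CCC[C@@H](C)[C@@]1(C)CCC#C | intermediate
15 | dimethyl{(1E)-2-methyl-4-[(1R,6R)-1,2,6-trimethylcyclohex-2-en-1-yl]but-1-en-1-yl}alane | CC1=CCC[C@@H](C)[C@@]1(C)CC/C(C)=C/[Al](C)C | intermediate
16 | (5R,6R)-6-[(3E)-4-iodo-3-methylbut-3-en-1-yl]-1,5,6-trimethylcyclohex-1-ene | CC1=CCC[C@@H](C)[C@@]1(C)CC/C(C)=C/I | intermediate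
17 | (4-bromobut-1-yn-1-yl)trimethylsilane | C[Si](C)(C)C#CCCBr | starting material
18 | [4-(trimethylsilyl)but-3-yn-1-yl]zinc bromide | C[Si](C)(C)C#CCC[Zn]Br | intermediate
19 | trimethyl{(5E)-6-methyl-8-[(1R,6R)-1,2,6-trimethylcyclohex-2-en-1-yl]oct-5-en-1-yn-1-yl}silane | CC1=CCC[C@@H](C)[C@@]1(C)CC/C(C)=C/CCC#C[Si](C)(C)C | intermediate
20 | (5R,6R)-1,5,6-trimethyl-6-[(3E)-3-methyloct-3-en-7-yn-1-yl]cyclohex-1-ene | CC1=CCC[C@@H](C)[C@@]1(C)CC/C(C)=C/CCC#C | intermediate
21 | oxirane | C1CO1 | starting material
22 | {(1E,5E)-2,6-dimethyl-8-[(1R,6R)-1,2,6-trimethylcyclohex-2-en-1-yl]octa-1,5-dien-1-yl}dimethylalane | CC1=CCC[C@@H](C)[C@@]1(C)CC/C(C)=C/CC/C(C)=C/[Al](C)C | intermediate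
23 | lithium butyl{(1E,5E)-2,6-dimethyl-8-[(1R,6R)-1,2,6-trimethylcyclohex-2-en-1-yl]octa-1,5-dien-1-yl}dimethylalanate | CC1=CCC[C@@H](C)[C@@]1(C)CC/C(C)=C/CC/C(C)=C/[Al-](C)(C)CCCC.[Li+] | intermediate
24 | (3E,7E)-4,8-dimethyl-10-[(1R,6R)-1,2,6-trimethylcyclohex-2-en-1-yl]deca-3,7-dien-1-ol | CC1=CCC[C@@H](C)[C@@]1(C)CC/C(C)=C/CC/C(C)=C/CCO | intermediate
25 | (5R,6R)-6-[(3E,7E)-10-bromo-3,7-dimethyldeca-3,7-dien-1-yl]-1,5,6-trimethylcyclohex-1-ene | CC1=CCC[C@@H](C)[C@@]1(C)CC/C(C)=C/CC/C(C)=C/CCBr | intermediate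
26 | (3E,7E)-4,8-dimethyl-10-[(1R,6R)-1,2,6-trimethylcyclohex-2-en-1-yl]deca-3,7-dien-1-ylmagnesium bromide | CC1=CCC[C@@H](C)[C@@]1(C)CC/C(C)=C/CC/C(C)=C/CC[Mg]Br | intermediate
27 | prop-2-yn-1-ol | C#CCO | starting material
28 | carbon dioxide | O=C=O | starting material
29 | bromomagnesium prop-2-yn-1-olate | C#CCO[Mg]Br | intermediate
30 | 4-{(3E,7E)-4,8-dimethyl-10-[(1R,6R)-1,2,6-trimethylcyclohex-2-en-1-yl]deca-3,7-dien-1-yl}-2,5-dihydro-1,2-oxamagnesole | CC1=CCC[C@@H](C)[C@@]1(C)CC/C(C)=C/CC/C(C)=C/CCC1=C[Mg]OC1 | intermediate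
31 | (2Z,6E,10E)-3-(hydroxymethyl)-7,11-dimethyl-13-[(1R,6R)-1,2,6-trimethylcyclohex-2-en-1-yl]trideca-2,6,10-trienoic acid | CC1=CCC[C@@H](C)[C@@]1(C)CC/C(C)=C/CC/C(C)=C/CC/C(CO)=C/C(=O)O | intermediate
32 | 4-{(3E,7E)-4,8-dimethyl-10-[(1R,6R)-1,2,6-trimethylcyclohex-2-en-1-yl]deca-3,7-dien-1-yl}furan-2(5H)-one | CC1=CCC[C@@H](C)[C@@]1(C)CC/C(C)=C/CC/C(C)=C/CCC1=CC(=O)OC1 | target

**Step count**
Total steps: 15. Longest linear sequence: 15 steps, from 1 to 32; 17 enters in step 10, 21 in step 12, 27 and 28 in step 15.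

**Steps most likely to fail**

Step 15. The carbomagnesiation may be slow for an unactivated primary alkyl Grignard reagent. Proton transfer from the alkyne C–H of 29 could then consume 26 or quench 30 before carboxylation. The fallback sets out from Grignard reagent 26. Transmetalation with ZnBr2 in THF should give {(3E,7E)-4,8-dimethyl-10-[(1R,6R)-1,2,6-trimethylcyclohex-2-en-1-yl]deca-3,7-dien-1-yl}zinc bromide F1. A Negishi coupling of this homoallylzinc with commercial 4-bromofuran-2(5H)-one (Pd(PPh3)4, THF, rt) attaches the preformed butenolide at its β-carbon and comes back to the route at target 32.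

Step 2. The conjugate addition to an α-branched enone may stall, or may proceed with insufficient enantioselectivity. The fallback sets out from enone 4 and replaces steps 2 and 3.
- Corey–Bakshi–Shibata reduction ((R)-methyl oxazaborolidine, catecholborane, toluene, −78 °C) should give (1S)-2-allylcyclohex-2-en-1-ol F2.
- Hydroxyl-directed Simmons–Smith cyclopropanation (Et2Zn, CH2I2, CH2Cl2, 0 °C) places the methylene syn to the hydroxyl and gives (1R,2S,6S)-1-allylbicyclo[4.1.0]heptan-2-ol F3.
- Dess–Martin oxidation gives (1R,6S)-1-allylbicyclo[4.1.0]heptan-2-one F4.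
- Li in NH3 cleaves the cyclopropane bond that overlaps with the carbonyl. This turns the methylene into the C3 methyl and gives the same lithium enolate 7; MeI then gives ketone 8, where the route is rejoined.

Step 3. Facial selectivity in the methylation may be poor, because iodomethane is a small electrophile with an early transition state. The fallback sets out from enol acetate 6.
- MeLi followed by Me3SiCl gives {[(3R)-2-allyl-3-methylcyclohex-1-en-1-yl]oxy}trimethylsilane F5.
- Simmons–Smith cyclopropanation (Et2Zn, CH2I2, one equivalent) adds the bulky zinc carbenoid to the electron-rich enol ether on the face away from the C3 methyl and should give {[(1R,5R,6S)-6-allyl-5-methylbicyclo[4.1.0]heptan-1-yl]oxy}trimethylsilane F6.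
- NaOH in aqueous MeOH removes the silyl group and opens the cyclopropanolate at the bond between the carbinol carbon and the methylene. The former methylene is left as the C2 methyl, and the route is rejoined at ketone 8.

**Further compounds**
F1 | step 15 | {(3E,7E)-4,8-dimethyl-10-[(1R,6R)-1,2,6-trimethylcyclohex-2-en-1-yl]deca-3,7-dien-1-yl}zinc bromide | CC1=CCC[C@@H](C)[C@@]1(C)CC/C(C)=C/CC/C(C)=C/CC[Zn]Br
F2 | step 2 | (1S)-2-allylcyclohex-2-en-1-ol | O[C@H]1CCCC=C1CC=C
F3 | step 2 | (1R,2S,6S)-1-allylbicyclo[4.1.0]heptan-2-ol | O[C@H]1CCC[C@H]2C[C@@]12CC=C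
F4 | step 2 | (1R,6S)-1-allylbicyclo[4.1.0]heptan-2-one | O=C1CCC[C@H]2C[C@@]12CC=C
F5 | step 3 | {[(3R)-2-allyl-3-methylcyclohex-1-en-1-yl]oxy}trimethylsilane | C[Si](C)(C)OC1=C(CC=C)[C@H](C)CCC1
F6 | step 3 | {[(1R,5R,6S)-6-allyl-5-methylbicyclo[4.1.0]heptan-1-yl]oxy}trimethylsilane | C[Si](C)(C)O[C@@]12CCC[C@@H](C)[C@]1(CC=C)C2
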